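**Assumption:** enantiopure (R)-but-3-en-2-ol is taken as a stock chemical; the target stereocentre reads as R from the SMILES, and the triketone ring is drawn throughout in the tautomer of the target SMILES.

## Retrosynthetic overview

1. Target 11 ⇐ olefin cross-metathesis of the (R)-crotyl dimer 10 with 2-methylbut-2-ene (crotyl → prenyl).
2. 10 ⇐ dearomatising aromatic Claisen rearrangement of the (S)-but-3-en-2-yl aryl ether 9; the bought C–O stereocentre is relayed to the quaternary carbon through a chair transition state.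
3. 9 ⇐ methylene bridge from formaldehyde between ring A phenol 8 (one free ring position) and ring B ketone 7.
4. 8 ⇐ Mitsunobu inversion of (R)-but-3-en-2-ol on 4,6-disilylated 3-methylphlorbutyrophenone; the butanoyl groups come from Friedel–Crafts and Hoesch acylation of 2-methylphloroglucinol and 5-methoxyresorcinol.
5. Ring order: no ring is built. Both six-membered rings are bought as benzenes; ring A is dearomatised to the cyclohexadienone in the rearrangement, after the bridge is in place.

## Route

Step 1
Reactants: 1 2-methylbenzene-1,3,5-triol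
Product: 2 1-(2,4,6-trihydroxy-3-methylphenyl)butan-1-one
Conditions: butanoyl chloride (1.1 equiv), AlCl3 (3.5 equiv), PhNO2/CH2Cl2, 0 °C → 45 °C; aq HCl work-up
Reagents that add atoms: butanoyl chloride, CCCC(Cl)=O
Why: Friedel–Crafts C-acylation; the two free ring positions of 1 are equivalent, so a single mono-ketone forms and the chelated ketone resists a second acylation.

Step 2
Reactants: 2 1-(2,4,6-trihydroxy-3-methylphenyl)butan-1-one
Product: 3 1-{4,6-bis[(tert-butyldimethylsilyl)oxy]-2-hydroxy-3-methylphenyl}butan-1-one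
Conditions: TBSCl (2.1 equiv), imidazole (4 equiv), CH2Cl2/DMF, 0 °C → rt
Reagents that add atoms: tert-butyldimethylsilyl chloride, CC(C)(C)[Si](C)(C)Cl
Why: selective silyl ether formation; the non-chelated 4-OH and the less hindered 6-OH react with the bulky silyl chloride, while the 2-OH (hydrogen-bonded to the ketone and buttressed by the 3-methyl group) stays free.

Step 3
Reactants: 3 1-{4,6-bis[(tert-butyldimethylsilyl)oxy]-2-hydroxy-3-methylphenyl}butan-1-one; 4 (R)-but-3-en-2-ol
Product: 5 1-{2-[(2S)-but-3-en-2-yloxy]-4,6-bis[(tert-butyldimethylsilyl)oxy]-3-methylphenyl}butan-1-one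
Conditions: PPh3 (1.5 equiv), DIAD (1.5 equiv), THF (concentrated), 0 °C → rt
Reagents that add atoms: none
Why: Mitsunobu etherification; the phenol displaces the oxyphosphonium group by SN2 with inversion, so the bought (R)-carbinol becomes the (S)-aryl ether.

Step 4
Reactants: 6 5-methoxybenzene-1,3-diol
Product: 7 1-(2,4-dihydroxy-6-methoxyphenyl)butan-1-one
Conditions: PrCN, ZnCl2 (20 mol %), HCl (g), Et2O, 0 °C; then H2O, reflux; chromatography
Reagents that add atoms: butanenitrile, CCCC#N; water, O
Why: Houben–Hoesch acylation; the nitrilium ion attacks the activated ring without cleaving the methyl ether, and the two positions between OH and OMe outnumber the one between the two OH groups, so 7 is the major isomer (the symmetrical 2,6-dihydroxy-4-methoxy ketone is separated).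

Step 5
Reactants: 5 1-{2-[(2S)-but-3-en-2-yloxy]-4,6-bis[(tert-butyldimethylsilyl)oxy]-3-methylphenyl}butan-1-one; 7 1-(2,4-dihydroxy-6-methoxyphenyl)butan-1-one
Product: 9 1-[3-({3-butanoyl-4-[(2S)-but-3-en-2-yloxy]-2,6-dihydroxy-5-methylphenyl}methyl)-2,4-dihydroxy-6-methoxyphenyl]butan-1-one, via desilylated aryl ether 8 (not isolated)
Conditions: 1 M aq KOH (6 equiv), 1,4-dioxane, rt, 1 h; then 7 (3 equiv), 37% aq HCHO (1.0 equiv, slow addition), 0 °C → rt; 1 M HCl
Reagents that add atoms: formaldehyde, C=O
Why: hydroxide cleaves both aryl silyl ethers, then the classical formaldehyde condensation of phloroglucinols (hydroxymethylation, ortho-quinone methide, Michael addition) joins the only free position of 8 to C3 of 7, the excess of 7 channelling 8 into the mixed dimer; the C–O stereocentre is not touched.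

Step 6
Reactants: 9 1-[3-({3-butanoyl-4-[(2S)-but-3-en-2-yloxy]-2,6-dihydroxy-5-methylphenyl}methyl)-2,4-dihydroxy-6-methoxyphenyl]butan-1-one
Product: 10 (4R)-4-[(2E)-but-2-en-1-yl]-2-butanoyl-6-[(3-butanoyl-2,6-dihydroxy-4-methoxyphenyl)methyl]-3,5-dihydroxy-4-methylcyclohexa-2,5-dien-1-one
Conditions: degassed PhMe, 120 °C, sealed tube, 6–12 h
Reagents that add atoms: none
Why: dearomatising aromatic Claisen rearrangement ([3,3]-sigmatropic shift) through a chair transition state with the carbinol methyl pseudo-equatorial, which delivers the allyl terminus to one face of the methyl-bearing ortho carbon, so the (S) C–O centre becomes the (R) quaternary carbon with an (E)-crotyl chain; the other ortho carbon carries the acyl group, the para carbon is blocked by the bridge, and the product is held as the stable enolised triketone.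

Step 7
Reactants: 10 (4R)-4-[(2E)-but-2-en-1-yl]-2-butanoyl-6-[(3-butanoyl-2,6-dihydroxy-4-methoxyphenyl)methyl]-3,5-dihydroxy-4-methylcyclohexa-2,5-dien-1-one
Product: 11 (4R)-2-butanoyl-6-[(3-butanoyl-2,6-dihydroxy-4-methoxyphenyl)methyl]-3,5-dihydroxy-4-methyl-4-(3-methylbut-2-en-1-yl)cyclohexa-2,5-dien-1-one
Conditions: second-generation Grubbs catalyst (5 mol %), 2-methylbut-2-ene/CH2Cl2 (1:3), 40 °C
Reagents that add atoms: 2-methylbut-2-ene, CC=C(C)C
Why: olefin cross-metathesis exchanges the ethylidene end of the crotyl group for isopropylidene to give the prenyl group; free phenols and enols are tolerated by the ruthenium carbene, and the quaternary centre is not involved, so both alkene isomers of 10 that share the R centre converge on 11.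

## Compound list

1 | 2-methylbenzene-1,3,5-triol | Cc1c(O)cc(O)cc1O | starting material
2 | 1-(2,4,6-trihydroxy-3-methylphenyl)butan-1-one | CCCC(=O)c1c(O)cc(O)c(C)c1O | intermediate
3 | 1-{4,6-bis[(tert-butyldimethylsilyl)oxy]-2-hydroxy-3-methylphenyl}butan-1-one | CCCC(=O)c1c(O[Si](C)(C)C(C)(C)C)cc(O[Si](C)(C)C(C)(C)C)c(C)c1O | intermediate
4 | (R)-but-3-en-2-ol | C[C@@H](O)C=C | starting material
5 | 1-{2-[(2S)-but-3-en-2-yloxy]-4,6-bis[(tert-butyldimethylsilyl)oxy]-3-methylphenyl}butan-1-one | CCCC(=O)c1c(O[Si](C)(C)C(C)(C)C)cc(O[Si](C)(C)C(C)(C)C)c(C)c1O[C@@H](C)C=C | intermediate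
6 | 5-methoxybenzene-1,3-diol | COc1cc(O)cc(O)c1 | starting material
7 | 1-(2,4-dihydroxy-6-methoxyphenyl)butan-1-one | CCCC(=O)c1c(O)cc(O)cc1OC | intermediate
8 | 1-{2-[(2S)-but-3-en-2-yloxy]-4,6-dihydroxy-3-methylphenyl}butan-1-one | CCCC(=O)c1c(O)cc(O)c(C)c1O[C@@H](C)C=C | intermediate
9 | 1-[3-({3-butanoyl-4-[(2S)-but-3-en-2-yloxy]-2,6-dihydroxy-5-methylphenyl}methyl)-2,4-dihydroxy-6-methoxyphenyl]butan-1-one | CCCC(=O)c1c(O)c(Cc2c(O)cc(OC)c(C(=O)CCC)c2O)c(O)c(C)c1O[C@@H](C)C=C | intermediate
10 | (4R)-4-[(2E)-but-2-en-1-yl]-2-butanoyl-6-[(3-butanoyl-2,6-dihydroxy-4-methoxyphenyl)methyl]-3,5-dihydroxy-4-methylcyclohexa-2,5-dien-1-one | CCCC(=O)C1=C(O)[C@](C)(C/C=C/C)C(O)=C(Cc2c(O)cc(OC)c(C(=O)CCC)c2O)C1=O | intermediate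
11 | (4R)-2-butanoyl-6-[(3-butanoyl-2,6-dihydroxy-4-methoxyphenyl)methyl]-3,5-dihydroxy-4-methyl-4-(3-methylbut-2-en-1-yl)cyclohexa-2,5-dien-1-one | CCCC(=O)C1=C(O)[C@](C)(CC=C(C)C)C(O)=C(Cc2c(O)cc(OC)c(C(=O)CCC)c2O)C1=O | target

## Step count and risks

Total steps: 7. Longest linear sequence: 6 (steps 1, 2, 3, 5, 6, 7); step 4 is the side branch.

The three steps most likely to fail:

**Step 3 (Mitsunobu on a hindered, chelated phenol).** The risk is low conversion, SN2' ether or partial racemisation of the allylic carbinol. The fallback sets out from compound 3 and comes back at compound 5. The allyl unit is brought in as an alkyne. Mitsunobu reaction of 3 with (R)-but-3-yn-2-ol (C[C@@H](O)C#C; PPh3, DIAD, PhMe) goes with clean inversion, because the slimmer propargylic carbinol has no SN2' ether pathway. It gives 1-{2-[(2S)-but-3-yn-2-yloxy]-4,6-bis[(tert-butyldimethylsilyl)oxy]-3-methylphenyl}butan-1-one F1. Semi-hydrogenation (H2, Pd on CaCO3 poisoned with Pb(OAc)2, quinoline, EtOAc) then gives 5.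

**Step 5 (mixed methylene coupling).** The risk is a statistical mixture with homodimers and attack at C5 of 7. The fallback sets out from compound 7 and comes back at compound 9. Ring B is made the electrophile. Treating 7 with dimethylmethylideneammonium iodide (C=[N+](C)C.[I-]) in MeCN gives the Mannich base 1-{3-[(dimethylamino)methyl]-2,4-dihydroxy-6-methoxyphenyl}butan-1-one F2. Compound 5 is desilylated on its own (aq KOH, dioxane, then HCl) to isolated 8. Heating F2 with 8 in dioxane at 80 °C expels dimethylamine, and the ortho-quinone methide of ring B is captured by the single free position of 8 to give 9 without any homodimer of 8.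

**Step 6 (Claisen rearrangement on the dimer).** The risks are scrambling of the methylene bridge on heating, migration to the acyl-bearing or bridge-bearing carbon, and imperfect chair/E selectivity, which lowers the ee. The fallback sets out from compound 5 and comes back at compound 10. The rearrangement is run before the bridge exists. Compound 5 is desilylated (aq KOH, dioxane, then HCl) to isolated 8. Heating 8 in degassed PhMe at 110 °C gives, by the same chair-controlled shift, (4R)-4-[(2E)-but-2-en-1-yl]-2-butanoyl-3,5-dihydroxy-4-methylcyclohexa-2,5-dien-1-one F3; the temperature is kept low because the para position is free at this stage. Condensation of F3 with 7 (3 equiv) and aq HCHO in dilute aq KOH at 0 °C then gives 10.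

## Further compounds

F1 | step 3 | 1-{2-[(2S)-but-3-yn-2-yloxy]-4,6-bis[(tert-butyldimethylsilyl)oxy]-3-methylphenyl}butan-1-one | CCCC(=O)c1c(O[Si](C)(C)C(C)(C)C)cc(O[Si](C)(C)C(C)(C)C)c(C)c1O[C@@H](C)C#C
F2 | step 5 | 1-{3-[(dimethylamino)methyl]-2,4-dihydroxy-6-methoxyphenyl}butan-1-one | CCCC(=O)c1c(O)c(CN(C)C)c(O)cc1OC
F3 | step 6 | (4R)-4-[(2E)-but-2-en-1-yl]-2-butanoyl-3,5-dihydroxy-4-methylcyclohexa-2,5-dien-1-one | CCCC(=O)C1=C(O)[C@](C)(C/C=C/C)C(O)=CC1=O
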